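Catalyst is a conserved charge: free catalyst, catalyst intermediate and spent catalyst sum to what went in, and spent catalyst has no way back. These flasks are therefore booked per mole of catalyst, which is the limiting charge here rather than the reagent. The possible steps are these. Substrate and free catalyst reversibly give open intermediate, which reversibly binds free catalyst as catalyst intermediate. Reagent turns that into target and frees the catalyst. Free catalyst interconverts target and isomer of the product, and free catalyst plus target gives spent catalyst.

all flasks: substrate 1.2 M; free catalyst 0.2 mol%

| run | reagent | remark | time |
|---|---|---|---|
| green | 1 equiv | the very flask that is asked about, followed so far |  |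
| teal | 2 equiv | run made earlier |  |
| flask | 1.00 equiv |  | 50 min |

| run | time / min | target / % | isomer of the product / % |
|---|---|---|---|
| green | 1.33 | 14.2 | 3.8 |
| green | 3.00 | 18.7 | 7.8 |
| green | 6.00 | 19.3 | 7.9 |
| green | 15.0 | 19.0 | 8.2 |
| teal | 8.00 | 25.4 | 7.8 |
| teal | 20.0 | 26.5 | 9.8 |
| teal | 25.0 | 25.8 | 8.2 |
| teal | 40.0 | 24.4 | 6.2 |

(each reading ± 1 percentage point)

- the numbers in the tables scatter with a standard deviation of 1 percentage point
- what may be going on: free catalyst + open intermediate <-> catalyst intermediate; free catalyst + target -> spent catalyst; reagent + catalyst intermediate -> free catalyst + target; target + free catalyst <-> isomer of the product + free catalyst; substrate + free catalyst <-> free catalyst + open intermediate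

- share of target in target plus isomer of the product at 10 s
- share of target in target plus isomer of the product at 2.5 min
- share of target in target plus isomer of the product at 50 min

The two latest green readings, at 6.00 min and 15.0 min, stand level within their scatter and average 19.1% target and 8.05% isomer. With one reagent per product, about 72.8% of the reagent remains, so the books must close on the catalyst.

Isomerisation and catalyst death both need free catalyst meeting target, so while the way back from isomer stays small, each mole of catalyst lost should carry a fixed count of isomer, a selectivity factor. Call it Q, the moles of isomer at the plateau per mole of catalyst charged. As read from green, Q = 40.2, with 95.8 moles of target in the other column. The teal run, with twice the reagent, averages 8.00% isomer, level with green, while its target column reads 25.5%, or 128 moles.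

My reckoning for the green flask at 50 min is the closed ledger, a share of 70.4%. Isomer comes after target, so the share at 10 s should lie above the 78.9% read at 1.33 min, and at 2.5 min between that and the 70.6% read at 3.00 min.

The forecast gives 96%, 72% and 70.5%, calling the plateau “a frozen kinetic value, not necessarily equilibrium”.

The flask gives 97.3%, 74.9% and 71.2%.

    free catalyst + open intermediate ⇌ catalyst intermediate (K = 1.67 M⁻¹, k = 17.6 M⁻¹ s⁻¹)
    free catalyst + target → spent catalyst (k = 0.0950 M⁻¹ s⁻¹)
    reagent + catalyst intermediate → free catalyst + target (k = 3.93 M⁻¹ s⁻¹)
    target + free catalyst ⇌ isomer of the product + free catalyst, rate k4*[free catalyst]*[target] forward; the back reaction follows from the equilibrium constant (K = 6.52, k = 3.94 M⁻¹ s⁻¹)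
    substrate + free catalyst ⇌ free catalyst + open intermediate (K = 0.680, k = 45.0 M⁻¹ s⁻¹)

At 50.0 min the asked flask holds 100% of its catalyst as spent catalyst, with 19.7% target and 7.98% isomer, which is 39.9 moles of isomer per mole of catalyst. A neighbouring flask charged with 0.08 mol% of free catalyst should then hold 3.22% isomer by the same tally. It ends with 3.25% isomer beside 14.8% target, a share of 82.0%.

The numbers in the tables are simulated with constants of no real substance; noise was put on by code.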